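**Retrosynthetic overview**

1. Target ⇒ its 7,7''-dibenzyl ether. The two free phenols are unmasked last by neutral hydrogenolysis, so that no base meets the finished stereocentres.
2. Dibenzyl ether ⇒ 1,4-bis(4-methoxyphenyl)buta-1,3-diyne + 2 × 4-(benzyloxy)-2-hydroxy-6-methoxybenzaldehyde. Both pyranone rings are cut at once, each at O1–C2 and C4–C3 (O1''–C2'' and C4''–C3''). Forward, this is a twofold rhodium-catalysed alkyne hydroacylation followed in the same flask by a twofold catalyst-controlled oxa-Michael closure.
3. Enabling feature: the C2 axis through the C3–C3'' bond turns the chain C2–C3–C3''–C2'' into a conjugated diyne. In each half O1 and the C4 carbonyl are ortho neighbours on ring A (a salicylaldehyde). C3 and C3'' lie α to the C4 and C4'' ketones, so they can settle trans to the anisyl groups once C2 and C2'' are fixed.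
4. Ring order: rings A and B come ready-made in the building blocks; the two pyranone rings (rings C) are formed last and together in the key step.
5. Building blocks: the diyne by oxidative dimerisation of 4-ethynylanisole; the aldehyde from 2,4,6-trihydroxybenzaldehyde by 4-O-benzylation and mono-O-methylation.

Key step: step 4

Assumption: the 2,3-trans (diequatorial) arrangement in each flavanone ring is taken to be the thermodynamically preferred one, so that C3 and C3'' can be set by equilibration of the α-carbonyl centres once C2 and C2'' are fixed.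

**Route**

Step 1
Reactants: 1 1-ethynyl-4-methoxybenzene (2 equiv)
Product: 2 1,4-bis(4-methoxyphenyl)buta-1,3-diyne
Conditions: CuCl (5 mol %), TMEDA (10 mol %), O2 (1 atm), acetone, rt
Reagents that add atoms: none
Why: Glaser–Hay oxidative homocoupling, in which the copper acetylide of the terminal arylalkyne is oxidised by O2 and couples to the symmetrical 1,3-diyne; no stereocentre is formed.

Step 2
Reactants: 3 2,4,6-trihydroxybenzaldehyde
Product: 4 4-(benzyloxy)-2,6-dihydroxybenzaldehyde
Conditions: BnBr (1.05 equiv), NaHCO3 (1.2 equiv), KI (10 mol %), MeCN, 60 °C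
Reagents that add atoms: benzyl bromide, BrCc1ccccc1
Why: Williamson ether synthesis under weak-base control, in which the 4-hydroxyl (para to the formyl group and the only one not hydrogen-bonded to it) is the most acidic and should be benzylated first; no stereocentre is formed.

Step 3
Reactants: 4 4-(benzyloxy)-2,6-dihydroxybenzaldehyde
Product: 5 4-(benzyloxy)-2-hydroxy-6-methoxybenzaldehyde
Conditions: MeI (1.05 equiv), K2CO3 (1.1 equiv), acetone, rt
Reagents that add atoms: iodomethane, CI
Why: Williamson ether synthesis on two equivalent ortho hydroxyls, where after the first methylation the remaining hydroxyl is locked in a chelate with the formyl oxygen and should react far more slowly, so the reaction should stop at the mono-methyl ether; no stereocentre is formed.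

Step 4
Reactants: 2 1,4-bis(4-methoxyphenyl)buta-1,3-diyne (1 equiv); 5 4-(benzyloxy)-2-hydroxy-6-methoxybenzaldehyde (2.2 equiv)
Product: 9 (2S,3R,2''S,3''R)-7,7''-bis(benzyloxy)-5,5''-dimethoxy-2,2''-bis(4-methoxyphenyl)-3,3''-bichroman-4,4''-dione, via enynone 6 (not isolated), via bis-chalcone 7 (not isolated), via chalcone-flavanone 8 (not isolated)
Conditions: [Rh(cod)OH]2 (5 mol %), 1,1'-bis(diphenylphosphino)ferrocene (dppf, 10 mol %), toluene, 80 °C; then, same flask, N-[3,5-bis(trifluoromethyl)phenyl]-N'-(6'-methoxycinchonan-9-yl)thiourea (20 mol %; 9-epi-quinine or 9-epi-quinidine series, the pseudoenantiomer that gives the 2S,2''S product), −20 °C to rt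
Reagents that add atoms: none
Why: Proposed new method: in the first stage the aldehyde C–H bond of 5 adds oxidatively to a phenoxide-chelated monovalent rhodium centre, the acyl rhodium hydride adds syn across one triple bond of 2 with rhodium on the inner carbon (the alkenyl rhodium is conjugated with the second alkyne and the alkynyl group is the slimmer neighbour), C–C reductive elimination gives enynone 6, and a second cycle on the remaining enyne gives the (E,E)-bis(2'-hydroxychalcone) 7; the closest known reactions are the rhodium-catalysed hydroacylation of internal alkynes with salicylaldehydes, including its tandem oxa-Michael closure to trans-2,3-disubstituted chroman-4-ones, and, for the inner-carbon regiochemistry on a 1,3-diyne, the platinum-catalysed twofold hydrosilylation that gives 2,3-disilyl-1,3-dienes. In the second stage the bifunctional thiourea closes each pyranone ring by a 6-endo-trig oxa-Michael addition of the 2'-hydroxyl to the β-anisyl enone (first to 8, then to 9), the quinuclidine nitrogen acting as general base and the thiourea binding the aryl ketone, which is an established reaction type for 2'-hydroxychalcones. C2 and C2'' are set by the catalyst, which should deliver O1 to the same face of each enone (2S,2''S), and C3 and C3'' are set by protonation of the enols under the equilibrating amine conditions, which should place each C3 substituent trans to the neighbouring anisyl group (both equatorial), hence 2S,3R,2''S,3''R. The step needs regioselectivity (acyl groups to the two inner alkyne carbons), chemoselectivity (no ring closure during the rhodium stage) and enantio- plus diastereoselectivity; they rest on the conjugated diyne and enyne, on the hydrogen-bonded, twisted 2'-hydroxy-6'-methoxyaroyl groups, which are expected to close only slowly without an amine base, and on catalyst control acting twice. Because the catalyst acts on both halves, a wrong closure should mainly give the separable meso diastereomer and not the enantiomer, and a test on 7 for the sense of induction settles the choice of catalyst pseudoenantiomer.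

Step 5
Reactants: 9 (2S,3R,2''S,3''R)-7,7''-bis(benzyloxy)-5,5''-dimethoxy-2,2''-bis(4-methoxyphenyl)-3,3''-bichroman-4,4''-dione
Product: 10 4',4''',5,5''-tetramethylchamaejasmin
Conditions: H2 (1 atm), Pd/C (10 wt %), EtOAc, rt
Reagents that add atoms: none
Why: Heterogeneous catalytic hydrogenolysis of the two aryl benzyl ethers under neutral conditions, which should leave untouched the aryl ketones, the methyl ethers and the four base-labile stereocentres (C2/C2'' by retro-oxa-Michael opening, C3/C3'' by enolisation); no new stereocentre is formed.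

**Compound list**

1 | 1-ethynyl-4-methoxybenzene (4-ethynylanisole) | COc1ccc(C#C)cc1 | starting material
2 | 1,4-bis(4-methoxyphenyl)buta-1,3-diyne | COc1ccc(C#CC#Cc2ccc(OC)cc2)cc1 | intermediate
3 | 2,4,6-trihydroxybenzaldehyde | O=Cc1c(O)cc(O)cc1O | starting material
4 | 4-(benzyloxy)-2,6-dihydroxybenzaldehyde | O=Cc1c(O)cc(OCc2ccccc2)cc1O | intermediate
5 | 4-(benzyloxy)-2-hydroxy-6-methoxybenzaldehyde | COc1cc(OCc2ccccc2)cc(O)c1C=O | intermediate
6 | (2E)-1-[4-(benzyloxy)-2-hydroxy-6-methoxyphenyl]-4-(4-methoxyphenyl)-2-[(4-methoxyphenyl)methylidene]but-3-yn-1-one (enynone) | COc1ccc(/C=C(\C#Cc2ccc(OC)cc2)C(=O)c2c(O)cc(OCc3ccccc3)cc2OC)cc1 | intermediate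
7 | (2E,3E)-1,4-bis[4-(benzyloxy)-2-hydroxy-6-methoxyphenyl]-2,3-bis[(4-methoxyphenyl)methylidene]butane-1,4-dione (bis-chalcone) | COc1ccc(/C=C(C(=O)c2c(O)cc(OCc3ccccc3)cc2OC)\C(=C/c2ccc(OC)cc2)C(=O)c2c(O)cc(OCc3ccccc3)cc2OC)cc1 | intermediate
8 | (2S,3R)-7-(benzyloxy)-3-{(1E)-3-[4-(benzyloxy)-2-hydroxy-6-methoxyphenyl]-1-(4-methoxyphenyl)-3-oxoprop-1-en-2-yl}-5-methoxy-2-(4-methoxyphenyl)chroman-4-one (chalcone-flavanone) | COc1ccc([C@H]2Oc3cc(OCc4ccccc4)cc(OC)c3C(=O)[C@@H]2/C(=C\c2ccc(OC)cc2)C(=O)c2c(O)cc(OCc3ccccc3)cc2OC)cc1 | intermediate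
9 | (2S,3R,2''S,3''R)-7,7''-bis(benzyloxy)-5,5''-dimethoxy-2,2''-bis(4-methoxyphenyl)-3,3''-bichroman-4,4''-dione | COc1ccc([C@H]2Oc3cc(OCc4ccccc4)cc(OC)c3C(=O)[C@@H]2[C@H]2C(=O)c3c(OC)cc(OCc4ccccc4)cc3O[C@@H]2c2ccc(OC)cc2)cc1 | intermediate
10 | 4',4''',5,5''-tetramethylchamaejasmin, (2S,3R,2''S,3''R)-7,7''-dihydroxy-5,5''-dimethoxy-2,2''-bis(4-methoxyphenyl)-3,3''-bichroman-4,4''-dione | COc1ccc([C@H]2Oc3cc(O)cc(OC)c3C(=O)[C@@H]2[C@H]2C(=O)c3c(OC)cc(O)cc3O[C@@H]2c2ccc(OC)cc2)cc1 | target

**Step count**

Total step count: 5.
Longest linear sequence: 4 steps (3 → 4 → 5 → 9 → 10).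

**Steps most likely to fail**

Step 4 (Proposed new method). What may go wrong:
- the second hydroacylation may deliver the acyl group to the aryl-bearing alkyne carbon;
- the acyl rhodium hydride may lose CO before it adds to the alkyne;
- the ring closures may start without the chiral catalyst or run reversibly under it, which would erode enantio- and diastereocontrol.

Fallback for step 4: it sets out from compound 5 and comes back to the route at compound 7, which is then closed to 9 with the thiourea catalyst as in the second stage of step 4. The chain C4–C3–C3''–C4'' is built from acetylene and the C2 carbons are brought in by aldol chemistry, all by known reaction types. Protection of the phenol of 5 (MOMCl, i-Pr2NEt, CH2Cl2) gives 4-(benzyloxy)-2-methoxy-6-(methoxymethoxy)benzaldehyde F1. Twofold addition of ethynediylbis(magnesium bromide) (BrMgC≡CMgBr, THF, 0 °C) to F1 gives 1,4-bis[4-(benzyloxy)-2-methoxy-6-(methoxymethoxy)phenyl]but-2-yne-1,4-diol F2 as a mixture of diastereomers. Palladium-catalysed redox isomerisation (Pd2(dba)3, n-Bu3P, MeCN, 80 °C) gives 1,4-bis[4-(benzyloxy)-2-methoxy-6-(methoxymethoxy)phenyl]butane-1,4-dione F3. Twofold aldol addition (LiHMDS, THF, −78 °C, then 4-methoxybenzaldehyde) gives 1,4-bis[4-(benzyloxy)-2-methoxy-6-(methoxymethoxy)phenyl]-2,3-bis[hydroxy(4-methoxyphenyl)methyl]butane-1,4-dione F4. Twofold dehydration (MsCl, Et3N, then DBU, CH2Cl2) gives (2E,3E)-1,4-bis[4-(benzyloxy)-2-methoxy-6-(methoxymethoxy)phenyl]-2,3-bis[(4-methoxyphenyl)methylidene]butane-1,4-dione F5. HCl in MeOH at room temperature removes the two MOM groups and gives 7.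

Step 2. What may go wrong: alkylation may spread over the three hydroxyls and over the electron-rich ring carbons, so that the mono-benzyl ether is formed unselectively.

Fallback for step 2: it sets out from compound 3 and comes back at compound 5, bypassing 4. Twofold benzylation (BnBr 2.1 equiv, K2CO3, DMF, rt) should stop at 2,4-bis(benzyloxy)-6-hydroxybenzaldehyde F6, because the last hydroxyl is held by the formyl group. Forcing methylation (MeI, K2CO3, DMF, 50 °C) gives 2,4-bis(benzyloxy)-6-methoxybenzaldehyde F7. MgBr2·OEt2 (toluene–Et2O, reflux) then cleaves only the benzyl ether ortho to the formyl group through a magnesium chelate and gives 5.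

Step 3. What may go wrong: methylation may run on to the dimethyl ether or stop short, leaving a mixture that is hard to separate.

Fallback for step 3: it sets out from compound 4 and comes back at compound 5. Exhaustive methylation (MeI in excess, K2CO3, DMF, 50 °C) gives 4-(benzyloxy)-2,6-dimethoxybenzaldehyde F8. MgI2·OEt2 (1.1 equiv, toluene, 80 °C) removes one of the two equivalent ortho methyl groups through a magnesium chelate, the resulting phenoxide chelate being protected against a second cleavage, and gives 5.

**Further compounds**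

F1 | step 4 | 4-(benzyloxy)-2-methoxy-6-(methoxymethoxy)benzaldehyde | COCOc1cc(OCc2ccccc2)cc(OC)c1C=O
F2 | step 4 | 1,4-bis[4-(benzyloxy)-2-methoxy-6-(methoxymethoxy)phenyl]but-2-yne-1,4-diol (mixture of diastereomers) | COCOc1cc(OCc2ccccc2)cc(OC)c1C(O)C#CC(O)c1c(OC)cc(OCc2ccccc2)cc1OCOC
F3 | step 4 | 1,4-bis[4-(benzyloxy)-2-methoxy-6-(methoxymethoxy)phenyl]butane-1,4-dione | COCOc1cc(OCc2ccccc2)cc(OC)c1C(=O)CCC(=O)c1c(OC)cc(OCc2ccccc2)cc1OCOC
F4 | step 4 | 1,4-bis[4-(benzyloxy)-2-methoxy-6-(methoxymethoxy)phenyl]-2,3-bis[hydroxy(4-methoxyphenyl)methyl]butane-1,4-dione (mixture of diastereomers) | COCOc1cc(OCc2ccccc2)cc(OC)c1C(=O)C(C(O)c1ccc(OC)cc1)C(C(O)c1ccc(OC)cc1)C(=O)c1c(OC)cc(OCc2ccccc2)cc1OCOC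
F5 | step 4 | (2E,3E)-1,4-bis[4-(benzyloxy)-2-methoxy-6-(methoxymethoxy)phenyl]-2,3-bis[(4-methoxyphenyl)methylidene]butane-1,4-dione | COc1ccc(/C=C(C(=O)c2c(OCOC)cc(OCc3ccccc3)cc2OC)\C(=C/c2ccc(OC)cc2)C(=O)c2c(OCOC)cc(OCc3ccccc3)cc2OC)cc1
F6 | step 2 | 2,4-bis(benzyloxy)-6-hydroxybenzaldehyde | O=Cc1c(O)cc(OCc2ccccc2)cc1OCc1ccccc1
F7 | step 2 | 2,4-bis(benzyloxy)-6-methoxybenzaldehyde | COc1cc(OCc2ccccc2)cc(OCc2ccccc2)c1C=O
F8 | step 3 | 4-(benzyloxy)-2,6-dimethoxybenzaldehyde | COc1cc(OCc2ccccc2)cc(OC)c1C=O
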